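**Assumption:** the target is the (4R,5S,7S,8S,10R,11R) enantiomer encoded by the SMILES, with both esters as (Z)-2-methylbut-2-enoates (angelates). Locants C1–C11 are longipinane numbers (C1 carbonyl, C2=C3(CH3), C4/C11 bridgeheads, C5/C10 one-carbon bridges, C6 C(CH3)2, C7/C8 ester carbons, C9 CH2) and are used for the corresponding atoms of all intermediates.

## Retrosynthetic overview

1. 25 ⇐ diol 23 (double angeloylation) ⇐ α-hydroxy ketone 22 (hydroxyl-directed anti reduction).
2. Seven-membered ring, formed last: C7–C8 bond by intramolecular NHC cross-benzoin of dialdehyde 21; the C8 aldehyde is the acyl anion, the neopentyl C7 aldehyde the acceptor.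
3. 21 ⇐ bicyclic ketone 12: the C5 carbonyl takes on C6/C7 by Peterson olefination and reductive methylation; oxidation at C1 gives the enone.
4. Four- and six-membered rings, formed together and first: intramolecular vinylketene–alkene [2+2] of acid 9, with the C1 silyloxy stereocentre controlling the face.
5. 9 ⇐ asymmetric vinylogous Mukaiyama aldol of the dienolate of methyl 3-methylbut-2-enoate with enal 4 (from 3-methylbut-2-enal and HC(OMe)3).

## Route

Step 1
Reactants: 1 3-methylbut-2-enal
Product: 2 trimethyl{[(1E)-3-methylbuta-1,3-dien-1-yl]oxy}silane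
Conditions: Me3SiCl, Et3N, ZnCl2 (3 mol%), benzene, 25 → 80 °C; distillation
Reagents that add atoms: chlorotrimethylsilane, C[Si](C)(C)Cl
Why: γ-Deprotonation and O-silylation of the enal (silyl dienol ether formation) gives the 1-siloxy-1,3-diene that serves as the γ-nucleophilic C5 unit.

Step 2
Reactants: 2 trimethyl{[(1E)-3-methylbuta-1,3-dien-1-yl]oxy}silane; 3 trimethyl orthoformate
Product: 4 (2E)-5,5-dimethoxy-3-methylpent-2-enal
Conditions: ZnCl2 (10 mol%), CH2Cl2, 0 → 23 °C; chromatography (E isomer)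
Reagents that add atoms: none
Why: Vinylogous Mukaiyama alkylation: the dimethoxycarbenium ion from the orthoester attacks the terminal γ-carbon of the dienol ether (C8–C9 bond) and the conjugated enal is regenerated, E-favoured from the s-trans diene; the minor Z isomer is removed because it would give the C10 epimer later.

Step 3
Reactants: 4 (2E)-5,5-dimethoxy-3-methylpent-2-enal; 5 methyl 3-methylbut-2-enoate
Product: 7 methyl (2E,5S,6E)-5-hydroxy-9,9-dimethoxy-3,7-dimethylnona-2,6-dienoate, via silyl dienol ether 6 (not isolated)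
Conditions: 5, LiN(iPr)2, tBuMe2SiCl, THF/DMPU, −78 °C (crude 6); then 4, SiCl4 (1.1 equiv), N,N'-pentane-1,5-diylbis[(S)-N,3,5-trimethyl-3,5-dihydro-4H-dinaphtho[2,1-d:1',2'-f][1,3,2]diazaphosphepin-4-amine 4-oxide] (2 mol%), iPr2NEt (10 mol%), CH2Cl2, −78 °C; aq. NaHCO3
Reagents that add atoms: none
Why: Lewis-base-activated SiCl4 vinylogous Mukaiyama aldol: the dienolate reacts only at its γ-carbon (C1–C2 bond) to give the E-enoate, and the chiral phosphoramide-bound silyl cation directs attack to the Si face of the enal, setting the (5S) carbinol (C1 of the target); the catalyst enantiomer is the one chosen for Si-face addition.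

Step 4
Reactants: 7 methyl (2E,5S,6E)-5-hydroxy-9,9-dimethoxy-3,7-dimethylnona-2,6-dienoate
Product: 8 methyl (2E,5S,6E)-5-{[tert-butyl(dimethyl)silyl]oxy}-9,9-dimethoxy-3,7-dimethylnona-2,6-dienoate
Conditions: tBuMe2SiCl, imidazole, DMF, 23 °C
Reagents that add atoms: tert-butylchlorodimethylsilane, CC(C)(C)[Si](C)(C)Cl
Why: Silyl ether protection masks the alcohol for ketene generation and provides the bulky allylic group that later steers the cycloaddition face; the stereocentre is untouched.

Step 5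
Reactants: 8 methyl (2E,5S,6E)-5-{[tert-butyl(dimethyl)silyl]oxy}-9,9-dimethoxy-3,7-dimethylnona-2,6-dienoate
Product: 9 (2E,5S,6E)-5-{[tert-butyl(dimethyl)silyl]oxy}-9,9-dimethoxy-3,7-dimethylnona-2,6-dienoic acid
Conditions: LiOH, THF/MeOH/H2O, 40 °C; then HCl to pH 4, 0 °C
Reagents that add atoms: lithium hydroxide, [Li+].[OH-]
Why: Saponification of the methyl ester; silyl ether, dimethyl acetal and both alkenes are stable to aqueous hydroxide and to the brief cold mild-acid work-up.

Step 6
Reactants: 9 (2E,5S,6E)-5-{[tert-butyl(dimethyl)silyl]oxy}-9,9-dimethoxy-3,7-dimethylnona-2,6-dienoic acid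
Product: 12 (1R,2S,5R,7R)-2-{[tert-butyl(dimethyl)silyl]oxy}-7-(2,2-dimethoxyethyl)-7-methyl-4-methylidenebicyclo[3.1.1]heptan-6-one, via acid chloride 10 (not isolated), via vinylketene 11 (not isolated)
Conditions: 1-chloro-N,N,2-trimethylprop-1-en-1-amine, CH2Cl2, 0 °C; then slow addition to Et3N, toluene, 110 °C (high dilution)
Reagents that add atoms: none
Why: Intramolecular vinylketene–alkene [2+2] cycloaddition: the ketene carbonyl carbon (C5) bonds to the less substituted alkene carbon C11 and the ketene α-carbon C4 to the fully substituted C10, giving the bridged bicyclo[3.1.1]heptan-6-one. The E alkene places the C10 methyl syn to the three-carbon bridge, and allylic 1,3-strain at C1 (H eclipsing the alkene, silyloxy turned away from the C10 methyl) fixes the face, so C4, C10 and C11 arise with the target configuration.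

Step 7
Reactants: 12 (1R,2S,5R,7R)-2-{[tert-butyl(dimethyl)silyl]oxy}-7-(2,2-dimethoxyethyl)-7-methyl-4-methylidenebicyclo[3.1.1]heptan-6-one; 13 methyl 2-(trimethylsilyl)propanoate
Product: 16 methyl 2-[7-(2,2-dimethoxyethyl)-2-hydroxy-7-methyl-4-methylidenebicyclo[3.1.1]heptan-6-ylidene]propanoate (ring stereocentres as in 12; alkene geometry mixed), via lithium ester enolate 14 (not isolated), via silyl ether 15 (not isolated)
Conditions: 13, LiN(iPr)2, THF, −78 °C; 12, −78 → 23 °C; then Bu4NF, 23 °C; aq. NH4Cl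
Reagents that add atoms: none
Why: Peterson olefination: the α-silyl ester enolate adds to the strained, non-enolisable cyclobutanone and loses silanolate to form the C5=C6 alkylidene ester; fluoride then frees the C1 hydroxyl needed in the next step, and no stereocentre is created.

Step 8
Reactants: 16 methyl 2-[7-(2,2-dimethoxyethyl)-2-hydroxy-7-methyl-4-methylidenebicyclo[3.1.1]heptan-6-ylidene]propanoate
Product: 17 methyl 2-[7-(2,2-dimethoxyethyl)-2-hydroxy-7-methyl-4-methylidenebicyclo[3.1.1]heptan-6-yl]-2-methylpropanoate (new C5–H syn to the three-carbon bridge; other centres as in 12)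
Conditions: Li (2.5 equiv), NH3/THF, −78 °C; isoprene; MeI (3 equiv), −78 → −40 °C; aq. NH4Cl
Reagents that add atoms: iodomethane, CI
Why: Dissolving-metal (Birch-type) reductive alkylation: the enoate dianion is protonated at C5 by the neighbouring C1 hydroxyl, which sits over the bridge-side face, so H enters syn to the three-carbon bridge and the side chain ends on the face of the C9 chain; the lithium ester enolate is then C-methylated to the gem-dimethyl C6.

Step 9
Reactants: 17 methyl 2-[7-(2,2-dimethoxyethyl)-2-hydroxy-7-methyl-4-methylidenebicyclo[3.1.1]heptan-6-yl]-2-methylpropanoate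
Product: 19 2-[2-hydroxy-7-methyl-4-methylidene-7-(2-oxoethyl)bicyclo[3.1.1]heptan-6-yl]-2-methylpropanal (stereocentres as in 17), via aldehyde acetal 18 (not isolated)
Conditions: iBu2AlH (2.5 equiv), CH2Cl2, −78 °C; then 1 M HCl/THF, 0 → 23 °C
Reagents that add atoms: water, O
Why: Partial reduction of the α-quaternary methyl ester stops at the stable aluminium hemiacetal (aldehyde C7), and the acidic work-up hydrolyses the dimethyl acetal to the C8 aldehyde; no stereocentre is affected.

Step 10
Reactants: 19 2-[2-hydroxy-7-methyl-4-methylidene-7-(2-oxoethyl)bicyclo[3.1.1]heptan-6-yl]-2-methylpropanal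
Product: 21 2-[4,6-dimethyl-2-oxo-6-(2-oxoethyl)bicyclo[3.1.1]hept-3-en-7-yl]-2-methylpropanal (C6 methyl and C7–H syn to the enone bridge; absolute configuration as in the target), via unconjugated enone 20 (not isolated)
Conditions: Dess–Martin periodinane, NaHCO3, CH2Cl2, 0 °C; then Et3N, 23 °C
Reagents that add atoms: none
Why: Dess–Martin oxidation of the only alcohol gives the C1 ketone, and mild base moves the exocyclic β,γ-alkene into conjugation (C2=C3), forming the verbenone-type enone and removing the auxiliary C1 stereocentre.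

Step 11
Reactants: 21 2-[4,6-dimethyl-2-oxo-6-(2-oxoethyl)bicyclo[3.1.1]hept-3-en-7-yl]-2-methylpropanal
Product: 22 (4R,5S,7S,10R,11R)-7-hydroxylongipin-2-ene-1,8-dione
Conditions: cis-2-(pentafluorophenyl)-5a,10b-dihydro-4H,6H-indeno[2,1-b][1,2,4]triazolo[4,3-d][1,4]oxazin-2-ium tetrafluoroborate (15 mol%, enantiomer chosen for the 7S configuration of 22), Et3N (20 mol%), toluene, 23 °C
Reagents that add atoms: none
Why: Proposed new method: the carbene adds to the unhindered C8 aldehyde to give a Breslow acyl anion equivalent that attacks the non-enolisable, α-quaternary C7 aldehyde, closing the bridged seven-membered ring as the acyloin; the closest known chemistry is NHC-catalysed intramolecular crossed benzoin cyclisation of dialdehydes and keto-aldehydes to five- and six-membered acyloins. Attack on the enone (ketone carbonyl or β-carbon) would need a trans-fused five-membered ring on the cyclobutane and is excluded. The two faces of the C7 aldehyde are nearly equivalent in the substrate, so the chiral triazolium sets (7S); the enantiomer that favours this epimer is fixed in a first screen.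

Step 12
Reactants: 22 (4R,5S,7S,10R,11R)-7-hydroxylongipin-2-ene-1,8-dione
Product: 23 (4R,5S,7S,8S,10R,11R)-7,8-dihydroxylongipin-2-en-1-one
Conditions: Me4NBH(OAc)3 (5 equiv), MeCN/AcOH 1:1, −20 °C
Reagents that add atoms: none
Why: Saksena–Evans hydroxyl-directed reduction: the C7 alkoxy-bound borohydride delivers hydride to the C8 ketone on the face of the C7 oxygen, so the new C8 hydroxyl is trans to it (8S); the enone, which has no directing hydroxyl, is not reduced.

Step 13
Reactants: 23 (4R,5S,7S,8S,10R,11R)-7,8-dihydroxylongipin-2-en-1-one; 24 (2Z)-2-methylbut-2-enoic anhydride (angelic anhydride)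
Product: 25 (4R,5S,7S,8S,10R,11R)-1-oxolongipin-2-ene-7,8-diyl bis[(2Z)-2-methylbut-2-enoate] (CNP0355097.2)
Conditions: LiN(SiMe3)2 (2.3 equiv), THF, −20 °C; 24 (3 equiv), −20 → 0 °C; aq. NH4Cl
Reagents that add atoms: none
Why: Acylation of the pre-formed lithium alkoxides with the anhydride at low temperature esterifies both hindered secondary hydroxyls without nucleophilic catalysts, which avoids Z→E isomerisation of the angelate to the tiglate; no stereocentre is touched.

## Compound list

1 | 3-methylbut-2-enal | CC(C)=CC=O | starting material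
2 | trimethyl{[(1E)-3-methylbuta-1,3-dien-1-yl]oxy}silane | C=C(C)/C=C/O[Si](C)(C)C | intermediate
3 | trimethyl orthoformate | COC(OC)OC | starting material
4 | (2E)-5,5-dimethoxy-3-methylpent-2-enal | O=C/C=C(\C)CC(OC)OC | intermediate
5 | methyl 3-methylbut-2-enoate | COC(=O)C=C(C)C | starting material
6 | tert-butyl[(1-methoxy-3-methylbuta-1,3-dien-1-yl)oxy]dimethylsilane | C=C(C)C=C(OC)O[Si](C)(C)C(C)(C)C | intermediate (not isolated)
7 | methyl (2E,5S,6E)-5-hydroxy-9,9-dimethoxy-3,7-dimethylnona-2,6-dienoate | COC(=O)/C=C(\C)C[C@H](O)/C=C(\C)CC(OC)OC | intermediate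
8 | methyl (2E,5S,6E)-5-{[tert-butyl(dimethyl)silyl]oxy}-9,9-dimethoxy-3,7-dimethylnona-2,6-dienoate | COC(=O)/C=C(\C)C[C@H](O[Si](C)(C)C(C)(C)C)/C=C(\C)CC(OC)OC | intermediate
9 | (2E,5S,6E)-5-{[tert-butyl(dimethyl)silyl]oxy}-9,9-dimethoxy-3,7-dimethylnona-2,6-dienoic acid | OC(=O)/C=C(\C)C[C@H](O[Si](C)(C)C(C)(C)C)/C=C(\C)CC(OC)OC | intermediate
10 | (2E,5S,6E)-5-{[tert-butyl(dimethyl)silyl]oxy}-9,9-dimethoxy-3,7-dimethylnona-2,6-dienoyl chloride | ClC(=O)/C=C(\C)C[C@H](O[Si](C)(C)C(C)(C)C)/C=C(\C)CC(OC)OC | intermediate (not isolated)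
11 | (5S,6E)-5-{[tert-butyl(dimethyl)silyl]oxy}-9,9-dimethoxy-7-methyl-3-methylidenenona-1,6-dien-1-one (vinylketene) | O=C=CC(=C)C[C@H](O[Si](C)(C)C(C)(C)C)/C=C(\C)CC(OC)OC | intermediate (not isolated)
12 | (1R,2S,5R,7R)-2-{[tert-butyl(dimethyl)silyl]oxy}-7-(2,2-dimethoxyethyl)-7-methyl-4-methylidenebicyclo[3.1.1]heptan-6-one | COC(OC)C[C@@]1(C)[C@@H]2[C@@H](O[Si](C)(C)C(C)(C)C)CC(=C)[C@H]1C2=O | intermediate
13 | methyl 2-(trimethylsilyl)propanoate | COC(=O)C(C)[Si](C)(C)C | starting material
14 | lithium 1-methoxy-2-(trimethylsilyl)prop-1-en-1-olate | COC([O-])=C(C)[Si](C)(C)C.[Li+] | intermediate (not isolated)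
15 | methyl 2-[2-{[tert-butyl(dimethyl)silyl]oxy}-7-(2,2-dimethoxyethyl)-7-methyl-4-methylidenebicyclo[3.1.1]heptan-6-ylidene]propanoate | COC(OC)C[C@@]1(C)[C@@H]2[C@@H](O[Si](C)(C)C(C)(C)C)CC(=C)[C@H]1C2=C(C)C(=O)OC | intermediate (not isolated)
16 | methyl 2-[7-(2,2-dimethoxyethyl)-2-hydroxy-7-methyl-4-methylidenebicyclo[3.1.1]heptan-6-ylidene]propanoate | COC(OC)C[C@@]1(C)[C@@H]2[C@@H](O)CC(=C)[C@H]1C2=C(C)C(=O)OC | intermediate
17 | methyl 2-[7-(2,2-dimethoxyethyl)-2-hydroxy-7-methyl-4-methylidenebicyclo[3.1.1]heptan-6-yl]-2-methylpropanoate | COC(OC)C[C@@]1(C)[C@@H]2[C@@H](O)CC(=C)[C@H]1[C@@H]2C(C)(C)C(=O)OC | intermediate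
18 | 2-[7-(2,2-dimethoxyethyl)-2-hydroxy-7-methyl-4-methylidenebicyclo[3.1.1]heptan-6-yl]-2-methylpropanal | COC(OC)C[C@@]1(C)[C@@H]2[C@@H](O)CC(=C)[C@H]1[C@@H]2C(C)(C)C=O | intermediate (not isolated)
19 | 2-[2-hydroxy-7-methyl-4-methylidene-7-(2-oxoethyl)bicyclo[3.1.1]heptan-6-yl]-2-methylpropanal | O=CC[C@@]1(C)[C@@H]2[C@@H](O)CC(=C)[C@H]1[C@@H]2C(C)(C)C=O | intermediate
20 | 2-methyl-2-[6-methyl-4-methylidene-2-oxo-6-(2-oxoethyl)bicyclo[3.1.1]heptan-7-yl]propanal | O=CC[C@@]1(C)[C@@H]2C(=O)CC(=C)[C@H]1[C@@H]2C(C)(C)C=O | intermediate (not isolated)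
21 | 2-[4,6-dimethyl-2-oxo-6-(2-oxoethyl)bicyclo[3.1.1]hept-3-en-7-yl]-2-methylpropanal | O=CC[C@@]1(C)[C@@H]2C(=O)C=C(C)[C@H]1[C@@H]2C(C)(C)C=O | intermediate
22 | (4R,5S,7S,10R,11R)-7-hydroxylongipin-2-ene-1,8-dione | O=C1C[C@@]2(C)[C@@H]3C(=O)C=C(C)[C@H]2[C@@H]3C(C)(C)[C@@H]1O | intermediate
23 | (4R,5S,7S,8S,10R,11R)-7,8-dihydroxylongipin-2-en-1-one | O[C@H]1C[C@@]2(C)[C@@H]3C(=O)C=C(C)[C@H]2[C@@H]3C(C)(C)[C@@H]1O | intermediate
24 | (2Z)-2-methylbut-2-enoic anhydride | C/C=C(/C)C(=O)OC(=O)/C(C)=C\C | starting material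
25 | (4R,5S,7S,8S,10R,11R)-1-oxolongipin-2-ene-7,8-diyl bis[(2Z)-2-methylbut-2-enoate] | C/C=C(/C)C(=O)O[C@H]1C[C@@]2(C)[C@@H]3C(=O)C=C(C)[C@H]2[C@@H]3C(C)(C)[C@@H]1OC(=O)/C(C)=C\C | target

## Step count, risks and fallbacks

Total step count: 13. Longest linear sequence: 13 steps (1 → 25); 3, 5, 13 and 24 enter as purchased building blocks.

The three steps most likely to fail are steps 6, 8 and 11.

**Step 6 (ketene cycloaddition).** Risks are oligomerisation of the vinylketene and incomplete facial control by the C1 silyloxy group. The fallback sets out from 9 and replaces the thermal ketene cycloaddition by a Lewis-acid allenoate cycloaddition. The acid chloride is treated with Et3N in the presence of methyl 2-(triphenylphosphoranylidene)propanoate, so that the vinylketene is intercepted by Wittig olefination as the vinylallenoate methyl (7S,8E)-7-{[tert-butyl(dimethyl)silyl]oxy}-11,11-dimethoxy-2,9-dimethyl-5-methylideneundeca-2,3,8-trienoate F1. EtAlCl2 in CH2Cl2 at −78 °C then promotes the intramolecular allenoate–alkene [2+2], in which the central allene carbon bonds to C11 and the γ-carbon to C10. This gives 15 directly, here isolated, and Bu4NF brings the route back at 16.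

**Step 8 (C5 configuration).** Risks are protonation of C5 from the wrong face and O-methylation of the alkoxide. The fallback sets out from 12 and builds the C5–C6 bond with both methyls already in place. The lithium enolate of methyl 2-methylpropanoate adds to the cyclobutanone from the face away from the silyloxy group to give the tertiary alcohol methyl 2-[2-{[tert-butyl(dimethyl)silyl]oxy}-7-(2,2-dimethoxyethyl)-6-hydroxy-7-methyl-4-methylidenebicyclo[3.1.1]heptan-6-yl]-2-methylpropanoate F2. Acylation with methyl chlorooxoacetate and DMAP gives the methyl oxalate F3. Bu3SnH/AIBN in toluene at 80 °C removes the oxygen; the tertiary cyclobutyl radical keeps its bulky substituent away from the silyloxy-bearing bridge and takes hydrogen on the bridge side, giving the silyl ether of 17, F4. Bu4NF brings the route back at 17.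

**Step 11 (cross-benzoin).** Risks are the seven-membered ring size, competing aldol reaction of the C8 aldehyde, and the wrong C7 epimer. The fallback sets out from 19 and replaces the acyl-anion closure by a reductive ketyl (pinacol) coupling before the enone is made. tBuMe2SiCl/imidazole gives the silyl-protected dialdehyde F5. (C5H5)2TiPh in THF at −78 → 0 °C, a trans-selective pinacol reagent for dialdehydes, closes the ring to the trans-diol F6, with the other trans diastereomer removed by chromatography. LiN(SiMe3)2 and 24 give the bis-angelate F7, HF·pyridine gives the C1 alcohol F8, and Dess–Martin periodinane followed by Et3N brings the route back at 25.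

## Further compounds

F1 | step 6 | methyl (7S,8E)-7-{[tert-butyl(dimethyl)silyl]oxy}-11,11-dimethoxy-2,9-dimethyl-5-methylideneundeca-2,3,8-trienoate | COC(=O)C(C)=C=CC(=C)C[C@H](O[Si](C)(C)C(C)(C)C)/C=C(\C)CC(OC)OC
F2 | step 8 | methyl 2-[2-{[tert-butyl(dimethyl)silyl]oxy}-7-(2,2-dimethoxyethyl)-6-hydroxy-7-methyl-4-methylidenebicyclo[3.1.1]heptan-6-yl]-2-methylpropanoate | COC(OC)C[C@@]1(C)[C@@H]2[C@@H](O[Si](C)(C)C(C)(C)C)CC(=C)[C@H]1[C@]2(O)C(C)(C)C(=O)OC
F3 | step 8 | methyl oxalate ester of F2 | COC(OC)C[C@@]1(C)[C@@H]2[C@@H](O[Si](C)(C)C(C)(C)C)CC(=C)[C@H]1[C@]2(OC(=O)C(=O)OC)C(C)(C)C(=O)OC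
F4 | step 8 | methyl 2-[2-{[tert-butyl(dimethyl)silyl]oxy}-7-(2,2-dimethoxyethyl)-7-methyl-4-methylidenebicyclo[3.1.1]heptan-6-yl]-2-methylpropanoate | COC(OC)C[C@@]1(C)[C@@H]2[C@@H](O[Si](C)(C)C(C)(C)C)CC(=C)[C@H]1[C@@H]2C(C)(C)C(=O)OC
F5 | step 11 | 2-[2-{[tert-butyl(dimethyl)silyl]oxy}-7-methyl-4-methylidene-7-(2-oxoethyl)bicyclo[3.1.1]heptan-6-yl]-2-methylpropanal | O=CC[C@@]1(C)[C@@H]2[C@@H](O[Si](C)(C)C(C)(C)C)CC(=C)[C@H]1[C@@H]2C(C)(C)C=O
F6 | step 11 | (1S,4R,5S,7S,8S,10R,11R)-1-{[tert-butyl(dimethyl)silyl]oxy}-3-methylidenelongipinane-7,8-diol | O[C@H]1C[C@@]2(C)[C@@H]3[C@@H](O[Si](C)(C)C(C)(C)C)CC(=C)[C@H]2[C@@H]3C(C)(C)[C@@H]1O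
F7 | step 11 | bis[(2Z)-2-methylbut-2-enoate] of F6 | C/C=C(/C)C(=O)O[C@H]1C[C@@]2(C)[C@@H]3[C@@H](O[Si](C)(C)C(C)(C)C)CC(=C)[C@H]2[C@@H]3C(C)(C)[C@@H]1OC(=O)/C(C)=C\C
F8 | step 11 | (1S,4R,5S,7S,8S,10R,11R)-1-hydroxy-3-methylidenelongipinane-7,8-diyl bis[(2Z)-2-methylbut-2-enoate] | C/C=C(/C)C(=O)O[C@H]1C[C@@]2(C)[C@@H]3[C@@H](O)CC(=C)[C@H]2[C@@H]3C(C)(C)[C@@H]1OC(=O)/C(C)=C\C
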